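**Retrosynthetic overview**
1. 8 ⇒ 7: the oxirane is the only ring made (the arene is bought) and it is closed last. Both C–O bonds form by catalyst-controlled O-atom transfer to the Re face of the fully acylated 2-arylallyl acetate, which sets the single stereocentre.
2. 7 ⇒ 3 + 6: the aryl–vinyl bond comes from a Suzuki–Miyaura coupling. The acetate arrives on the boronate, so no free OH ever sits next to the labile aryl ester.
3. 3 ⇒ 1: two O-acylations sorted by pKa, phenoxide first and then the primary alcohol.
4. 6 ⇒ 4: α-selective protoboration of propargyl alcohol, then acetylation in the same flask.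

Assumption: 1 is taken as a stock catalogue compound, and the catalyst hand in step 4 (written as the (S,S)/L pair) is defined operationally as the pair that converts α-methylstyrene into (S)-2-methyl-2-phenyloxirane, which has the same spatial sense as 8.

**Route**

Step 1
Reactants: 1 2-bromo-5-(hydroxymethyl)phenol
Product: 3 4-bromo-3-(2-methylpropanoyloxy)benzyl pentanoate, via aryl isobutyrate 2 (not isolated)
Conditions: i) 1 M aq NaOH (1.0 equiv), i-PrCOCl (1.0 equiv), n-Bu4NHSO4 (5 mol %), CH2Cl2, 0 °C, 15 min; ii) organic layer separated and dried, n-BuCOCl (1.1 equiv), pyridine (1.5 equiv), 0 °C → rt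
Reagents that add atoms: isobutyryl chloride CC(C)C(=O)Cl; pentanoyl chloride CCCCC(=O)Cl
Why: One equivalent of hydroxide ionises only the phenol (pKa about 8.5), so the phase-transfer Schotten–Baumann acylation caps the phenoxide alone, and the remaining primary benzylic alcohol is then esterified by the second acyl chloride under pyridine without DMAP, which avoids acyl scrambling; no stereocentre is involved.

Step 2
Reactants: 4 prop-2-yn-1-ol
Product: 6 2-(4,4,5,5-tetramethyl-1,3,2-dioxaborolan-2-yl)allyl acetate, via borylallyl alcohol 5 (not isolated)
Conditions: B2pin2 (1.05 equiv), (SIMes)CuCl (2 mol %), NaOt-Bu (4 mol %), MeOH (1.1 equiv), THF, −50 → −15 °C; then Ac2O (1.5 equiv), Et3N (2 equiv), DMAP (5 mol %), 0 °C → rt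
Reagents that add atoms: bis(pinacolato)diboron CC1(C)OB(OC1(C)C)B1OC(C)(C)C(C)(C)O1; acetic anhydride CC(=O)OC(C)=O
Why: In this copper-catalysed protoboration (formal Markovnikov hydroboration) the N-aryl-NHC–Cu–Bpin species adds syn across the terminal alkyne with boron on the internal carbon, an orientation favoured by the propargylic oxygen, methanol then protonates the C–Cu bond and the alcohol is acetylated in the same flask; no stereocentre is involved.

Step 3
Reactants: 3 4-bromo-3-(2-methylpropanoyloxy)benzyl pentanoate; 6 2-(4,4,5,5-tetramethyl-1,3,2-dioxaborolan-2-yl)allyl acetate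
Product: 7 4-[3-(acetyloxy)prop-1-en-2-yl]-3-(2-methylpropanoyloxy)benzyl pentanoate
Conditions: XPhos Pd G3 (2 mol %), powdered K3PO4 (2 equiv), H2O (4 equiv), THF, 40 °C, 3 h (3 in 5 % excess)
Reagents that add atoms: none
Why: In this Suzuki–Miyaura coupling, oxidative addition of the aryl bromide to monoligated Pd(0) outruns ionisation of the allylic acetate (which for 7 is degenerate anyway, since the 2-aryl-π-allyl is symmetrical and acetate is the only partner), the bulky ligand handles the ortho-substituted bromide and the α-substituted vinylboronate, and solid phosphate with only a few equivalents of water spares the aryl ester; no stereocentre is involved.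

Step 4
Reactants: 7 4-[3-(acetyloxy)prop-1-en-2-yl]-3-(2-methylpropanoyloxy)benzyl pentanoate
Product: 8 4-[(2S)-2-(acetyloxymethyl)oxiran-2-yl]-3-(2-methylpropanoyloxy)benzyl pentanoate (target)
Conditions: [Fe(OTf)2((S,S)-Me2N-PDP)] (2 mol %; Me2N-PDP = N,N'-bis[(4-dimethylaminopyridin-2-yl)methyl]-2,2'-bipyrrolidine), N-(1,8-naphthaloyl)-L-isoleucine (3 mol %), 30 % aq H2O2 (1.8 equiv, syringe pump, 30 min), MeCN, −30 °C; cold aq NaHCO3, Et3N-washed silica
Reagents that add atoms: hydrogen peroxide OO
Why: Proposed new method: enantioselective epoxidation of an α-(acyloxymethyl)styrene that has no directing OH, using a bio-inspired iron catalyst; H2O2 binds to the Fe centre of the C2-symmetric aminopyridine complex, the coordinated amino-acid carboxylic acid protonates the distal oxygen and triggers O–O heterolysis to an electrophilic Fe(V)(O)(carboxylate), and this oxo attacks the unhindered terminal CH2 and closes on the benzylic carbon in one concerted asynchronous event, so both oxirane C–O bonds form here; the stereocentre is set by catalyst control, because the cleft between the bipyrrolidine backbone and the naphthalimide wall of the cis-bound carboxylate sorts the two C2 substituents (the ortho-twisted aryl group against CH2OAc, which takes the place of the α-alkyl group) and exposes the Re face at C2, giving (S)-8; 3 mol % acid, −30 °C and 30 min spare the three esters and the acid-labile benzylic epoxide; the closest known reaction type is the non-haem iron/aminopyridine–H2O2–carboxylic acid asymmetric epoxidation of simple α-alkylstyrenes, which has not been shown for allylic esters or ortho-acyloxy aryl groups.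

**Compound list**
1 | 2-bromo-5-(hydroxymethyl)phenol | OCc1ccc(Br)c(O)c1 | starting material
2 | 2-bromo-5-(hydroxymethyl)phenyl 2-methylpropanoate | CC(C)C(=O)Oc1cc(CO)ccc1Br | intermediate
3 | 4-bromo-3-(2-methylpropanoyloxy)benzyl pentanoate | CCCCC(=O)OCc1ccc(Br)c(OC(=O)C(C)C)c1 | intermediate
4 | prop-2-yn-1-ol | C#CCO | starting material
5 | 2-(4,4,5,5-tetramethyl-1,3,2-dioxaborolan-2-yl)prop-2-en-1-ol | C=C(CO)B1OC(C)(C)C(C)(C)O1 | intermediate
6 | 2-(4,4,5,5-tetramethyl-1,3,2-dioxaborolan-2-yl)allyl acetate | CC(=O)OCC(=C)B1OC(C)(C)C(C)(C)O1 | intermediate
7 | 4-[3-(acetyloxy)prop-1-en-2-yl]-3-(2-methylpropanoyloxy)benzyl pentanoate | CCCCC(=O)OCc1ccc(C(=C)COC(C)=O)c(OC(=O)C(C)C)c1 | intermediate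
8 | 4-[(2S)-2-(acetyloxymethyl)oxiran-2-yl]-3-(2-methylpropanoyloxy)benzyl pentanoate | CCCCC(=O)OCc1ccc([C@@]2(COC(C)=O)CO2)c(OC(=O)C(C)C)c1 | target

**Totals**
- Total steps: 4, of which steps 1 and 2 are telescoped two-stage operations.
- Longest linear sequence: 3 (1 → 3 → 7 → 8).

**Three steps most likely to fail**

(a) Step 4, the new epoxidation.
- Risks: too low an ee, or the opposite sense, on this twisted and inductively deactivated alkene. Lewis-acid opening of the benzylic epoxide is also possible. 8 offers no crystalline handle for upgrading the ee.
- The sense of induction is checked by chiral HPLC against material from the fallback.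
- The fallback is known chemistry and uses hydroxyl-directed control instead of pocket control. It sets out from 3 and from 5, which is now isolated instead of being acetylated. Suzuki–Miyaura coupling of 3 with 5 under the step 3 conditions gives 4-(3-hydroxyprop-1-en-2-yl)-3-(2-methylpropanoyloxy)benzyl pentanoate F1, which is used at once. Catalytic Sharpless asymmetric epoxidation (Ti(OiPr)4 10 mol %, D-(−)-diisopropyl tartrate 12 mol %, t-BuOOH, 4 Å sieves, CH2Cl2, −20 °C) gives 4-[(2R)-2-(hydroxymethyl)oxiran-2-yl]-3-(2-methylpropanoyloxy)benzyl pentanoate F2. F2 has the same spatial arrangement as 8, and the descriptor is R only because CH2OH ranks below the ring CH2. L-(+)-tartrate gives (S)-glycidol and the (2S)-series, hence the D-(−) ester here. Acetylation (Ac2O, Et3N, cat. DMAP, −20 → 0 °C) comes back to the route at 8.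
- This fallback costs one more step and places a free OH next to the aryl ester, with a risk of acyl migration, which is why it is not the main line.

(b) Step 3, the coupling.
- Risks: Pd(0) ionisation of the allylic acetate in 6 or 7 followed by allyl–vinyl coupling, loss of acetate from the boronate, and partial cleavage of the aryl ester.
- The fallback installs the allylic oxygen by C–H oxidation instead of bringing it in on the C3 unit. It sets out from 3. Suzuki–Miyaura coupling with commercial isopropenylboronic acid pinacol ester under the same catalyst and base gives 3-(2-methylpropanoyloxy)-4-(prop-1-en-2-yl)benzyl pentanoate F3. Pd(II)-catalysed allylic C–H acetoxylation (Pd(OAc)2 10 mol %, 1,4-benzoquinone 2 equiv, AcOH, 45 °C) proceeds through the symmetrical 2-aryl-π-allyl complex, so regiochemistry is not an issue, and comes back at 7. The medium is acidic, no free OH appears, and step 2 becomes unnecessary.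

(c) Step 1, the sequential acylation.
- Risk: any cross-acylation gives homologous mixed esters that are hard to separate from 3.
- The fallback uses biocatalytic chemoselectivity in reversed order. It sets out from 1. Immobilised Candida antarctica lipase B with vinyl pentanoate (MTBE, 30 °C) acylates only the primary alcohol and gives 4-bromo-3-hydroxybenzyl pentanoate F4, which is purified. Isobutyryl chloride and Et3N (CH2Cl2, 0 °C) then cap the phenol and come back at 3.

**Further compounds**
F1 | step 4 | 4-(3-hydroxyprop-1-en-2-yl)-3-(2-methylpropanoyloxy)benzyl pentanoate | CCCCC(=O)OCc1ccc(C(=C)CO)c(OC(=O)C(C)C)c1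
F2 | step 4 | 4-[(2R)-2-(hydroxymethyl)oxiran-2-yl]-3-(2-methylpropanoyloxy)benzyl pentanoate | CCCCC(=O)OCc1ccc([C@@]2(CO)CO2)c(OC(=O)C(C)C)c1
F3 | step 3 | 3-(2-methylpropanoyloxy)-4-(prop-1-en-2-yl)benzyl pentanoate | CCCCC(=O)OCc1ccc(C(C)=C)c(OC(=O)C(C)C)c1
F4 | step 1 | 4-bromo-3-hydroxybenzyl pentanoate | CCCCC(=O)OCc1ccc(Br)c(O)c1
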